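**Plan**

- Retrosynthesis (ring atoms: O1, C2 lactone carbonyl, C3, C4 enol carbon, C5 stereocentre): cut first the benzyl ether on the C5 CH2OH, then the exocyclic C3–acyl bond, then the ring bond O1–C5, then C3–C4 of the open chain.
- Enabling feature: C5 is a secondary ring carbon that carries ring oxygen O1 and sits directly beside the C4 carbonyl carbon. As an α-keto carbon it is primed for SN2, so the only ring can be closed last at O1–C5 with inversion.
- Forward: O-benzyl-D-serine gives an (R)-glycerate ester; a Claisen condensation with tert-butyl acetate builds C3–C4; the furanone ring closes at O1–C5; the C15 acyl chain is joined at C3; debenzylation ends the route.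
- Stereochemistry: the single centre C5 comes from D-serine (R), is kept through diazotisation (double inversion) and is inverted once, in the ring closure, to the (S) configuration of the target.

Key step: step 7

Assumption: the acyl tetronic acids are written as their 4-hydroxy enol tautomers, which stand for the freely equilibrating tautomer set, and methanesulfonic anhydride replaces the sulfonyl chloride so that no chloride is present.

Step 1
Reactants: 1 O-benzyl-D-serine [(R)-2-amino-3-(benzyloxy)propanoic acid]
Product: 4 (R)-3-(benzyloxy)-2-hydroxypropanoic acid, via diazonium carboxylate 2 (not isolated), via α-lactone 3 (not isolated)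
Conditions: NaNO2, 1 M aq. H2SO4, 0 °C → rt
Reagents that add atoms: water (O)
Why: Diazotisation of the α-amino acid (van Slyke-type deamination) should go with net retention, because the carboxylate expels N2 from 2 to give α-lactone 3 and water then opens 3, each with inversion, so the (R) centre of D-serine is carried into 4.

Step 2
Reactants: 4 (R)-3-(benzyloxy)-2-hydroxypropanoic acid
Product: 5 methyl (R)-3-(benzyloxy)-2-hydroxypropanoate
Conditions: MeOH, cat. H2SO4, 50 °C
Reagents that add atoms: methanol (CO)
Why: Fischer esterification in excess methanol leaves the stereocentre and the benzyl ether untouched.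

Step 3
Reactants: 5 methyl (R)-3-(benzyloxy)-2-hydroxypropanoate
Product: 6 methyl (R)-3-(benzyloxy)-2-[(tert-butyldimethylsilyl)oxy]propanoate
Conditions: TBSCl, imidazole, DMF, rt
Reagents that add atoms: tert-butyldimethylsilyl chloride (CC(C)(C)[Si](C)(C)Cl)
Why: Imidazole-mediated silyl ether formation masks the secondary hydroxyl, so that no alkoxide is present in the condensation that could later lactonise onto the ester with retention.

Step 4
Reactants: 6 methyl (R)-3-(benzyloxy)-2-[(tert-butyldimethylsilyl)oxy]propanoate; 7 tert-butyl acetate
Product: 9 tert-butyl (R)-5-(benzyloxy)-4-[(tert-butyldimethylsilyl)oxy]-3-oxopentanoate, via lithium enolate of tert-butyl acetate 8 (not isolated)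
Conditions: 7 (3.3 equiv), LiN(iPr)2 (3.2 equiv), THF, −78 °C; then 6, −78 → −40 °C; AcOH quench
Reagents that add atoms: none
Why: In this crossed Claisen condensation the enolate 8 should add to the methyl ester at −78 °C faster than it removes the hindered C2 proton, and the β-keto ester is held as its enolate until the quench (hence the excess of 8), so the silyloxy stereocentre should survive.

Step 5
Reactants: 9 tert-butyl (R)-5-(benzyloxy)-4-[(tert-butyldimethylsilyl)oxy]-3-oxopentanoate
Product: 10 tert-butyl (R)-5-(benzyloxy)-4-hydroxy-3-oxopentanoate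
Conditions: HF·pyridine, pyridine, THF, 0 °C → rt
Reagents that add atoms: none
Why: Fluoride-mediated desilylation under buffered, weakly acidic conditions should free the hydroxyl without lactonisation, since a tert-butyl ester resists acyl substitution by the neighbouring alcohol under these conditions.

Step 6
Reactants: 10 tert-butyl (R)-5-(benzyloxy)-4-hydroxy-3-oxopentanoate
Product: 11 tert-butyl (R)-5-(benzyloxy)-4-[(methylsulfonyl)oxy]-3-oxopentanoate
Conditions: Ms2O (1.3 equiv), 2,4,6-collidine (2 equiv), CH2Cl2, −20 → 0 °C; cold aqueous work-up, used crude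
Reagents that add atoms: methanesulfonic anhydride (CS(=O)(=O)OS(C)(=O)=O)
Why: Sulfonylation of the secondary alcohol occurs at oxygen and retains the configuration at carbon, the anhydride keeps chloride out (chloride could displace the activated α-keto mesylate and open a double-inversion leak), and the hindered weak base should not enolise the ketone toward the stereocentre.

Step 7
Reactants: 11 tert-butyl (R)-5-(benzyloxy)-4-[(methylsulfonyl)oxy]-3-oxopentanoate
Product: 13 (S)-5-[(benzyloxy)methyl]-4-hydroxyfuran-2(5H)-one, via cyclic alkoxy-oxocarbenium mesylate 12 (not isolated)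
Conditions: 2,6-di-tert-butylpyridine (1.2 equiv), MeCN (0.05 M), 60–70 °C
Reagents that add atoms: none
Why: Proposed new method: the carbonyl oxygen of the tert-butyl ester should displace the mesylate at C5 from the rear in an intramolecular SN2 O-alkylation, and the resulting cyclic alkoxy-oxocarbenium ion 12 should shed its tert-butyl group as isobutene to leave the lactone carbonyl, so that O1 is the former ester carbonyl oxygen. The closest known reaction type is the thermal cyclisation of 4-halo-3-oxo esters to tetronic acids through the ester carbonyl, together with the familiar participation of tert-butyl ester and tert-butyl carbamate carbonyls in sulfonate displacements with loss of isobutene; what is untested is the union of the two on a stereodefined secondary α-keto sulfonate. The furanone ring closes in 5-exo-tet mode. C5 is controlled by the substrate alone: backside attack turns the (R)-mesylate into the (S)-lactone. The step needs clean inversion rather than ionisation, enolisation toward C5 or a double displacement; the C4 carbonyl next to C5 speeds the SN2 path and destabilises a cation, the medium holds no halide, and the only base is a hindered pyridine that should not enolise the ketone but removes the methanesulfonic acid that would otherwise cleave the tert-butyl ester of unreacted 11. Closing the ring before C3 carries its acyl group leaves no second enol oxygen to compete for C5, and staying at or below 70 °C keeps clear of the thermal fragmentation of tert-butyl β-keto esters to acylketenes.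

Step 8
Reactants: 13 (S)-5-[(benzyloxy)methyl]-4-hydroxyfuran-2(5H)-one; 14 13-methyltetradecanoic acid
Product: 17 (S)-5-[(benzyloxy)methyl]-4-hydroxy-3-(13-methyltetradecanoyl)furan-2(5H)-one, via O-acylisourea 15 (not isolated), via 4-O-acyl tetronate 16 (not isolated)
Conditions: DCC (1.2 equiv), DMAP (1.5 equiv), CH2Cl2, 0 °C → rt; 1 M HCl wash
Reagents that add atoms: none
Why: Carbodiimide esterification at O4 (Steglich conditions) followed by DMAP-promoted O-to-C acyl migration (Fries-type 1,3-shift) to the nucleophilic C3 is the standard entry to 3-acyl tetronic acids, is driven by formation of the chelated triketone enol, and should leave C5 untouched.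

Step 9
Reactants: 17 (S)-5-[(benzyloxy)methyl]-4-hydroxy-3-(13-methyltetradecanoyl)furan-2(5H)-one
Product: 18 (S)-4-hydroxy-5-(hydroxymethyl)-3-(13-methyltetradecanoyl)furan-2(5H)-one (CNP0160106.1)
Conditions: H2 (1 atm), 10% Pd/C, EtOAc, rt
Reagents that add atoms: none
Why: Catalytic hydrogenolysis should cleave the benzyl ether while the fully substituted, conjugated enol double bond and the chelated acyl carbonyl stay inert at atmospheric pressure.

**Compound list**

1 | O-benzyl-D-serine, (R)-2-amino-3-(benzyloxy)propanoic acid | N[C@H](COCc1ccccc1)C(=O)O | starting material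
2 | (R)-3-(benzyloxy)-2-diazoniopropanoate (diazonium carboxylate) | N#[N+][C@H](COCc1ccccc1)C(=O)[O-] | intermediate
3 | (S)-3-[(benzyloxy)methyl]oxiran-2-one (α-lactone) | O1[C@@H](COCc2ccccc2)C1=O | intermediate
4 | (R)-3-(benzyloxy)-2-hydroxypropanoic acid | O[C@H](COCc1ccccc1)C(=O)O | intermediate
5 | methyl (R)-3-(benzyloxy)-2-hydroxypropanoate | O[C@H](COCc1ccccc1)C(=O)OC | intermediate
6 | methyl (R)-3-(benzyloxy)-2-[(tert-butyldimethylsilyl)oxy]propanoate | CC(C)(C)[Si](C)(C)O[C@H](COCc1ccccc1)C(=O)OC | intermediate
7 | tert-butyl acetate | CC(=O)OC(C)(C)C | starting material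
8 | lithium enolate of tert-butyl acetate (lithium 1-tert-butoxyethen-1-olate) | [Li+].C=C([O-])OC(C)(C)C | intermediate
9 | tert-butyl (R)-5-(benzyloxy)-4-[(tert-butyldimethylsilyl)oxy]-3-oxopentanoate | CC(C)(C)[Si](C)(C)O[C@H](COCc1ccccc1)C(=O)CC(=O)OC(C)(C)C | intermediate
10 | tert-butyl (R)-5-(benzyloxy)-4-hydroxy-3-oxopentanoate | O[C@H](COCc1ccccc1)C(=O)CC(=O)OC(C)(C)C | intermediate
11 | tert-butyl (R)-5-(benzyloxy)-4-[(methylsulfonyl)oxy]-3-oxopentanoate | CS(=O)(=O)O[C@H](COCc1ccccc1)C(=O)CC(=O)OC(C)(C)C | intermediate
12 | (S)-5-[(benzyloxy)methyl]-2-tert-butoxy-4-oxo-4,5-dihydro-3H-furan-1-ium methanesulfonate | CC(C)(C)OC1=[O+][C@@H](COCc2ccccc2)C(=O)C1.CS(=O)(=O)[O-] | intermediate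
13 | (S)-5-[(benzyloxy)methyl]-4-hydroxyfuran-2(5H)-one | O=C1C=C(O)[C@H](COCc2ccccc2)O1 | intermediate
14 | 13-methyltetradecanoic acid | CC(C)CCCCCCCCCCCC(=O)O | starting material
15 | N,N'-dicyclohexyl-O-(13-methyltetradecanoyl)isourea | CC(C)CCCCCCCCCCCC(=O)OC(=NC1CCCCC1)NC1CCCCC1 | intermediate
16 | (S)-2-[(benzyloxy)methyl]-5-oxo-2,5-dihydrofuran-3-yl 13-methyltetradecanoate | CC(C)CCCCCCCCCCCC(=O)OC1=CC(=O)O[C@H]1COCc2ccccc2 | intermediate
17 | (S)-5-[(benzyloxy)methyl]-4-hydroxy-3-(13-methyltetradecanoyl)furan-2(5H)-one | CC(C)CCCCCCCCCCCC(=O)C1=C(O)[C@H](COCc2ccccc2)OC1=O | intermediate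
18 | (S)-4-hydroxy-5-(hydroxymethyl)-3-(13-methyltetradecanoyl)furan-2(5H)-one | CC(C)CCCCCCCCCCCC(=O)C1=C(O)[C@H](CO)OC1=O | target

**Step count**

Total steps: 9. Longest linear sequence: 9 steps (from 1 to 18).

**Steps most likely to fail**

1. Step 7. The ester carbonyl oxygen may be too weak a nucleophile below the temperature at which the tert-butyl β-keto ester fragments, or slow enolisation toward C5 may erode the configuration before displacement. The fallback uses known chemistry and sets out from 5. A Mitsunobu esterification with acetic acid (PPh3, DIAD, THF, 0 °C) forms the O1–C5 bond intermolecularly with inversion and should give methyl (S)-2-acetoxy-3-(benzyloxy)propanoate F1. A Dieckmann cyclisation of F1 with LiN(SiMe3)2 (2.2 equiv, THF, −78 °C, acidic work-up) then closes C3–C4 without touching C5 and comes back to the route at 13.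

2. Step 6. Sulfonylation beside the ketone may be accompanied by base-induced enolisation with epimerisation, by loss of benzyl alcohol through β-elimination, or by uncontrolled reaction of the activated sulfonate during work-up. The fallback sets out from 10 and avoids the sulfonate altogether. A Mitsunobu inversion with 4-nitrobenzoic acid (PPh3, DIAD, THF, 0 °C) should give tert-butyl (S)-5-(benzyloxy)-4-[(4-nitrobenzoyl)oxy]-3-oxopentanoate F2. Methanolysis (K2CO3, MeOH, 0 °C; the β-keto ester is held as its enolate) frees tert-butyl (S)-5-(benzyloxy)-4-hydroxy-3-oxopentanoate F3. Trifluoroacetic acid in CH2Cl2 then closes the lactone by acyl substitution with retention at C5 and comes back to the route at 13, so steps 6 and 7 are both bypassed.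

3. Step 4. Proton transfer from C2 of ester 6 to the strongly basic ester enolate would lead to racemisation or to β-elimination of benzyl alcohol, and consumption of enolate by the product may leave the condensation incomplete. The fallback sets out from 6 and builds the β-keto ester under neutral conditions (Masamune–Brooks-type chain extension). Saponification (LiOH, THF/H2O, 0 °C) gives (R)-3-(benzyloxy)-2-[(tert-butyldimethylsilyl)oxy]propanoic acid F4. Carbonyldiimidazole in THF converts it into the acyl imidazolide (R)-3-(benzyloxy)-2-[(tert-butyldimethylsilyl)oxy]-1-(1H-imidazol-1-yl)propan-1-one F5. Mg(O2CCH2CO2tBu)2, made in the flask from mono-tert-butyl malonate, MgCl2 and Et3N, is C-acylated to the acylmalonate half ester 2-[(R)-3-(benzyloxy)-2-[(tert-butyldimethylsilyl)oxy]propanoyl]-3-tert-butoxy-3-oxopropanoic acid F6 (its magnesium salt in the flask), which loses CO2 on mild acidic work-up and comes back to the route at 9.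

**Further compounds**

F1 | step 7 | methyl (S)-2-acetoxy-3-(benzyloxy)propanoate | CC(=O)O[C@@H](COCc1ccccc1)C(=O)OC
F2 | step 6 | tert-butyl (S)-5-(benzyloxy)-4-[(4-nitrobenzoyl)oxy]-3-oxopentanoate | O=C(O[C@@H](COCc1ccccc1)C(=O)CC(=O)OC(C)(C)C)c1ccc(cc1)[N+](=O)[O-]
F3 | step 6 | tert-butyl (S)-5-(benzyloxy)-4-hydroxy-3-oxopentanoate | O[C@@H](COCc1ccccc1)C(=O)CC(=O)OC(C)(C)C
F4 | step 4 | (R)-3-(benzyloxy)-2-[(tert-butyldimethylsilyl)oxy]propanoic acid | CC(C)(C)[Si](C)(C)O[C@H](COCc1ccccc1)C(=O)O
F5 | step 4 | (R)-3-(benzyloxy)-2-[(tert-butyldimethylsilyl)oxy]-1-(1H-imidazol-1-yl)propan-1-one | CC(C)(C)[Si](C)(C)O[C@H](COCc1ccccc1)C(=O)n1ccnc1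
F6 | step 4 | 2-[(R)-3-(benzyloxy)-2-[(tert-butyldimethylsilyl)oxy]propanoyl]-3-tert-butoxy-3-oxopropanoic acid | CC(C)(C)[Si](C)(C)O[C@H](COCc1ccccc1)C(=O)C(C(=O)O)C(=O)OC(C)(C)C
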